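## Structural features

The target 30 is a 4-aryl-3,4-dihydrocoumarin. Benzene ring A (C4a, C5, C6, C7, C8, C8a) is fused through C4a and C8a to a six-membered lactone (O1, C2, C3, C4); C4 carries the 4-hydroxyphenyl ring B and C8 carries a 3-phenylpropanoyl chain. C4 is the only stereocentre (S). It is doubly benzylic, β to the lactone carbonyl and has no stereogenic neighbour, so the task is absolute, not relative, configuration. Ring A is pentasubstituted: O1 on C8a, the acyl carbon on C8, a hydroxyl on C7, hydrogen on C6, a hydroxyl on C5 and the C4 branch on C4a. This is a phloroglucinol nucleus whose three oxygens play three different roles. The lactone is an aryl ester, opened by base or alcohols; once O5 is free it can re-close on O5 and turn the 8-acyl into the 6-acyl skeleton. The electron-rich ring A also invites oxidation, attack at C6 and acid-induced ipso cleavage of C4–C4a, which would racemise C4. The real difficulty is regiochemical: O1 must be told apart from O5 and O7, and C8 from C6, at positions that are electronically almost alike, while C4 stays a single enantiomer. The key step uses the fact that the ring-A carbons divide into a four-carbon vinylketene unit (C8a, C6, C5, C4a) and a two-carbon oxygenated alkyne unit (C8, C7). Built this way, O1 appears as a free phenol, O7 as a silyl ether and O5 as a benzyl ether, and the acyl carbon reaches C8 as a ketal.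

## Logic of the disconnections

30 ⇒ 29. The two O–benzyl bonds (on O5 and on ring B) are the last to be freed. Benzyl is the one group that leaves under neutral, non-nucleophilic conditions, and O5 must stay covered to the end because a free O5 beside the lactone allows acyl migration. Nothing is gained in skeleton; the gain is a safe last step. The forward step must spare the aryl ketone and the aryl ester.

29 ⇒ 28. The O7–Si bond is cut. The silyl group is what the alkyne partner brings with it, and it is orthogonal to benzyl. The demand is a fluoride source that does not open the lactone.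

28 ⇒ 26 (through 27). The lactone bond O1–C2 is cut and the C8 carbonyl is masked as a dioxolane. In 26 only O1 is free, so ring closure has one possible outcome; the ketal is needed because the alkyne of the next disconnection must be electron-rich. The gain is an open-chain ester that has been present since the start. The acid must serve both events without ionising C4–C4a.

26 ⇒ 16 + 21. Three bonds of ring A are cut: C8a–C8, C6–C7 and C4a–C8a. Ring A disappears, leaving a four-carbon piece carrying the stereocentre and O5 and a two-carbon piece carrying O7 and the acyl carbon. This is the largest gain of the route: a pentasubstituted benzene with three different oxygens becomes two small π components. The forward step must join C8a to C8 and not to C7, must be run thermally, and must leave the benzylic centre alone.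

16 ⇒ 6 + 13 (through 14 and 15). The two ring bonds of the four-membered ring that are absent in the acid are cut (in target numbering C8a–C6, which the key step later breaks again, and C4a–C5). The stereocentre then sits in an open-chain hemiester, and O5 with its benzyl group comes from a two-carbon alkyne. The ketene must be generated without exchanging the two arms of the hemiester, which would racemise it, and 13 must be handled cold.

6 ⇒ 5 ⇒ 4 ⇒ 1 + 2. Cutting the ester C–O bond of 6 turns the stereocentre into the prochiral centre of the symmetric 5. 5 is the dehydrated form of 4, and in 4 the two C–C bonds at the benzylic carbon are cut, giving 1 and two molecules of 2. The only stereocentre is thus traced to an achiral compound made in one operation from bulk chemicals. The forward step must select one of two enantiotopic carbonyl groups.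

13 ⇒ 10 ⇒ 7 + 8. The O–C(sp) bond is cut: both alkyne carbons come from 8, the oxygen and its benzyl group from 7. The demand is two losses of chloride without warming.

21 ⇒ 18 ⇒ 17. The O–Si bond and the alkyne are cut. The oxygen-bearing alkyne carbon is the ester carbon of 18, the other alkyne carbon is a one-carbon insert, and 18 is the ketal of 17. The gain is a commercial keto ester. The demand is a 1,2-shift of the ketal-bearing carbon and silylation on oxygen, not carbon.

## Other disconnections considered

Alternative 1: The cut removes C3 from the lactone ring (C2–C3 and C3–C4) and leads back to the 3-arylbenzofuran A1.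
- Forward step: dichlorocarbene (from thermolysis of Cl3CCO2Na) would add to the furan C2=C3 bond of A1, and the dichlorocyclopropane would open with loss of chloride to the 3-chlorochromenylium salt A2.
- In favour: ring A is bought, not built, and the new carbon can enter at one place only. On simplicity of raw materials and on steps up to the key step this plan is the better one.
- Against: A2 is flat at C4 and at the wrong oxidation level. C2 must still be oxidised, the chlorine removed and the C3–C4 double bond reduced enantioselectively beside the bulky O5 substituent. The electron-rich ring A, the ether oxygens and the enolisable ketone offer the carbene other targets. Making A1 meets the same O1/O5 and C6/C8 ambiguity that the chosen plan avoids.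
- Comparison: structurally, the chosen plan builds ring A with labelled oxygens and brings C4 in from a desymmetrised diacid, whereas here ring A is kept and C4 is left to a late reduction. Mechanistically, a cheletropic addition and cyclopropyl-to-allyl cation opening is as well understood as the pericyclic cascade (equal). In step economy the long endgame after A2 should cancel the short start.

Alternative 2: The cut removes O1 (O1–C8a and O1–C2) and leads to the indanone A3.
- Forward step: a peracid would add to the ketone of A3 and the aryl carbon would migrate in the Criegee intermediate to give the lactone A4.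
- In favour: the oxygen pattern of A3 is symmetrical, so its preparation raises no regiochemical question, and the migration does not touch C4. A4 should be reached in roughly half the steps that 28 needs here: on step count to the lactone this alternative is better, and on security of the stereocentre it is equal.
- Against: A4 has no carbon on C8. The acyl group would have to enter afterwards by electrophilic substitution, choosing C8 (beside the weakly donating lactone oxygen) over C6 (between two ether oxygens), under Lewis acids that also strip benzyl ethers and let the lactone migrate. Carrying the acyl group through the oxidation is no remedy, since the peracid would then face two aryl ketones. The migrating carbon is meta to both alkoxy groups, and the ring is open to peracid hydroxylation.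
- Comparison: structurally this route leaves exactly the C8/C6 question that the chosen plan settles by construction. Mechanistically a single ionic 1,2-shift is simpler than a four-stage cascade (better). The step advantage is real only if the late acylation can be made selective.

Alternative 3: The cut is C8–C8a in ring A together with O1–C2, leading to the pyranone A5.
- Forward step: Mg(OMe)2 in MeOH would open the pyranone at its lactone carbonyl, the doubly activated C8 methylene would attack the new ester at C8a (Claisen mode), and after aromatisation the C8a hydroxyl would lactonise onto the side-chain ester to give A6, which is the same compound as 29.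
- In favour: the route is biomimetic, the three oxygens are differentiated by construction just as in the chosen plan (equal), and ring A and the lactone form in one flask. No silyl ether has to be removed, so the endgame is one step shorter (better).
- Against: in A5 the stereocentre is β to an ester and carries a stabilised carbon leaving group, so methoxide can racemise it by retro-Michael and Michael addition. The opened polyketone can fold in aldol modes or re-close to a pyranone. A5 itself needs an enantioselective C-alkylation and a side-chain acylation that are not short.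
- Comparison: structurally both plans build ring A; mechanistically an ionic condensation under base stands against a neutral thermal cascade, which is kinder to the stereocentre. In step economy the two should be close, with the chosen plan paying for two sensitive alkynes and this one for A5.

Key step: step 9

Assumption: the lipase-catalysed methanolysis of 5 is taken to give the (S)-hemiester 6, the sense known for this enzyme with 3-arylglutaric anhydrides; the configuration of 6 is to be confirmed by correlation before it is carried on.

Remark: the benzylic descriptor is S in 6, R in 14–16 and 22–25, and S again from 26 on. Only the CIP ranking of the substituents changes; no bond at this carbon is made or broken after step 3.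

## Route

Step 1
Reactants: 1 4-(benzyloxy)benzaldehyde; 2 ethyl acetoacetate
Product: 4 3-[4-(benzyloxy)phenyl]pentanedioic acid, via bis-acetoacetate Michael adduct 3 (not isolated)
Conditions: 2 (2.1 equiv), piperidine (cat.), EtOH, rt; then aq KOH (excess), EtOH, reflux; HCl to pH 1
Reagents that add atoms: potassium hydroxide, [K+].[OH-]
Why: Knoevenagel condensation and Michael addition of a second molecule of 2 give 3; hot hydroxide then removes both acetyl groups by retro-Claisen cleavage and saponifies the esters. The benzyl ether is inert to base and the product is achiral, with a prochiral C3.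

Step 2
Reactants: 4 3-[4-(benzyloxy)phenyl]pentanedioic acid
Product: 5 4-[4-(benzyloxy)phenyl]oxane-2,6-dione
Conditions: Ac2O, 120 °C; evaporate; crystallise from toluene
Reagents that add atoms: none
Why: Dehydrative cyclisation of a glutaric acid to its six-membered anhydride. The symmetric anhydride offers two enantiotopic carbonyl groups to the next step.

Step 3
Reactants: 5 4-[4-(benzyloxy)phenyl]oxane-2,6-dione
Product: 6 (3S)-3-[4-(benzyloxy)phenyl]-5-methoxy-5-oxopentanoic acid
Conditions: MeOH (3 equiv), immobilised Candida antarctica lipase B, t-BuOMe, 25 °C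
Reagents that add atoms: methanol, CO
Why: Enzymatic desymmetrisation by enantiotopic-group-selective alcoholysis of a prochiral cyclic anhydride. The serine of the lipase is acylated by one carbonyl group only and methanol releases the methyl ester, so the active-site pocket sets C3 as S.

Step 4
Reactants: 7 benzyl alcohol; 8 trichloroethylene
Product: 10 {[(E)-1,2-dichloroethenyl]oxy}methylbenzene, via dichloroacetylene 9 (not isolated)
Conditions: KH (1.2 equiv), THF, 0 °C; then 8 (1.1 equiv), −40 °C → rt
Reagents that add atoms: none
Why: The alkoxide eliminates HCl from 8 to give 9 and then adds to it in anti fashion, which gives the (E)-dichlorovinyl ether. This is the standard entry to ynol ethers from alcohols.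

Step 5
Reactants: 10 {[(E)-1,2-dichloroethenyl]oxy}methylbenzene
Product: 13 (ethynyloxy)methylbenzene, via benzyl chloroethynyl ether 11 (not isolated), via lithium benzyloxyethynide 12 (not isolated)
Conditions: n-BuLi (2.2 equiv), Et2O, −78 → −40 °C; MeOH, −78 °C; cold aqueous work-up; kept as a cold CH2Cl2 solution and used at once
Reagents that add atoms: none
Why: Dehydrochlorination to 11 and chlorine–lithium exchange give 12, which is protonated at low temperature. The ether is handled cold because benzyl alkynyl ethers rearrange sigmatropically on heating.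

Step 6
Reactants: 6 (3S)-3-[4-(benzyloxy)phenyl]-5-methoxy-5-oxopentanoic acid; 13 (ethynyloxy)methylbenzene
Product: 16 methyl (3R)-3-[4-(benzyloxy)phenyl]-3-[2-(benzyloxy)-4-oxocyclobut-2-en-1-yl]propanoate (both epimers at the ring carbon), via acid chloride 14 (not isolated), via aldoketene 15 (not isolated)
Conditions: (COCl)2 (1.2 equiv), DMF (cat.), CH2Cl2, 0 °C, evaporate cold; then slow addition to 13 (2 equiv), Et3N (1.5 equiv), CH2Cl2, 0 °C → rt
Reagents that add atoms: none
Why: Dehydrochlorination of 14 gives 15, which is trapped by a regiospecific ketene–ynol ether [2+2] cycloaddition (ketene carbonyl carbon to the unsubstituted alkyne carbon) to give the 3-alkoxycyclobutenone. 14 is made and used cold so that the ester and acid chloride termini cannot exchange through a cyclic acyloxonium ion, which would racemise the material. The benzylic centre is α to no carbonyl and is untouched; the new ring stereocentre forms unselectively and vanishes in step 9.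

Step 7
Reactants: 17 ethyl 2-oxo-4-phenylbutanoate
Product: 18 ethyl 2-(2-phenylethyl)-1,3-dioxolane-2-carboxylate
Conditions: (Me3SiOCH2)2 (1.5 equiv), Me3SiOSO2CF3 (5 mol %), CH2Cl2, −78 → 0 °C; pyridine quench
Reagents that add atoms: 1,2-bis(trimethylsilyloxy)ethane, C[Si](C)(C)OCCO[Si](C)(C)C
Why: Silyl-triflate-catalysed ketalisation of the activated ketone with the bis(silyl) ether of the diol, driven by formation of the disiloxane. Aprotic conditions avoid transesterification of the ethyl ester by free glycol.

Step 8
Reactants: 18 ethyl 2-(2-phenylethyl)-1,3-dioxolane-2-carboxylate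
Product: 21 triisopropyl({[2-(2-phenylethyl)-1,3-dioxolan-2-yl]ethynyl}oxy)silane, via lithium dibromoenolate 19 (not isolated), via lithium ynolate 20 (not isolated)
Conditions: CH2Br2 (1.1 equiv), lithium 2,2,6,6-tetramethylpiperidide (1.1 equiv), THF, −78 °C; LiN(SiMe3)2 (1.1 equiv); n-BuLi (2 equiv), −78 → 0 °C; i-Pr3SiCl (1.3 equiv), −78 → 0 °C
Reagents that add atoms: dibromomethane, BrCBr; chlorotri(propan-2-yl)silane, CC(C)[Si](Cl)(C(C)C)C(C)C
Why: Kowalski homologation stopped at the ynolate: LiCHBr2 adds to the ester, the dibromo ketone is enolised to 19, and bromine–lithium exchange with 1,2-shift of the ketal carbon gives 20. The bulky silyl chloride captures 20 on oxygen to give the siloxyalkyne.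

Step 9
Reactants: 16 methyl (3R)-3-[4-(benzyloxy)phenyl]-3-[2-(benzyloxy)-4-oxocyclobut-2-en-1-yl]propanoate; 21 triisopropyl({[2-(2-phenylethyl)-1,3-dioxolan-2-yl]ethynyl}oxy)silane
Product: 26 methyl (3S)-3-[4-(benzyloxy)phenyl]-3-{6-(benzyloxy)-2-hydroxy-3-[2-(2-phenylethyl)-1,3-dioxolan-2-yl]-4-[(triisopropylsilyl)oxy]phenyl}propanoate, via alkoxyvinylketene 22 (not isolated), via 4-vinylcyclobutenone 23 (not isolated), via dienylketene 24 (not isolated), via cyclohexa-2,4-dienone 25 (not isolated)
Conditions: 21 (1.3 equiv), degassed toluene (0.3 M), 80 → 110 °C, argon, no irradiation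
Reagents that add atoms: none
Why: Heating opens 16 by conrotatory 4π cleavage to 22 with the side chain turning outward, so that the benzylic C–H never lies beside the ketene terminus; light would also give the inward isomer and invite a 1,5-hydrogen shift that destroys the stereocentre, hence thermal activation only. The ketene carbonyl carbon (C8a) then bonds to the nucleophilic, oxygen-remote carbon of 21 (C8) and the ketene α-carbon (C6) to the oxygen-bearing carbon (C7) in a [2+2] cycloaddition to give 23. Strain drives a second 4π opening of 23 to 24, which closes ring A by a thermally allowed disrotatory 6π electrocyclisation (C4a–C8a) to 25; enolisation gives the phenol 26. The closest known reaction type is the Danheiser benzannulation of cyclobutenones with siloxyalkynes. No stereocentre is formed: the sp3 ring carbons of 16, 23 and 25 all end as aromatic carbons, and the benzylic centre is a spectator outside the reacting π system. The selectivity that matters is the regiochemistry of the [2+2] step, fixed by the polarisation of the ynol ether against the electrophilic ketene carbon, so that C8 arrives between the free hydroxyl on C8a and the silyl ether on C7, with the benzyl ether on C5. A small excess of 21 at moderate concentration is meant to hold back ketene dimerisation and acylation of 26 by 22.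

Step 10
Reactants: 26 methyl (3S)-3-[4-(benzyloxy)phenyl]-3-{6-(benzyloxy)-2-hydroxy-3-[2-(2-phenylethyl)-1,3-dioxolan-2-yl]-4-[(triisopropylsilyl)oxy]phenyl}propanoate
Product: 28 (4S)-5-(benzyloxy)-4-[4-(benzyloxy)phenyl]-8-(3-phenylpropanoyl)-7-[(triisopropylsilyl)oxy]-3,4-dihydro-2H-chromen-2-one, via keto phenol ester 27 (not isolated)
Conditions: p-TsOH·H2O (0.2 equiv), THF/H2O (10:1), 40 °C; then evaporate, toluene, 60 °C
Reagents that add atoms: water, O
Why: Aqueous acid hydrolyses the aryl ketal readily because the electron-rich ring stabilises the oxocarbenium ion; the only free phenol (O1) then lactonises onto the methyl ester, helped by the crowded ortho-substituted 3-arylpropanoate, and any ring closure that has already begun in step 9 ends at the same product. O5 and O7 are blocked, so the lactone cannot form on the wrong oxygen. The temperature is kept low so that acid cannot cleave C4–C4a by ipso protonation.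

Step 11
Reactants: 28 (4S)-5-(benzyloxy)-4-[4-(benzyloxy)phenyl]-8-(3-phenylpropanoyl)-7-[(triisopropylsilyl)oxy]-3,4-dihydro-2H-chromen-2-one
Product: 29 (4S)-5-(benzyloxy)-4-[4-(benzyloxy)phenyl]-7-hydroxy-8-(3-phenylpropanoyl)-3,4-dihydro-2H-chromen-2-one
Conditions: n-Bu4NF (1.1 equiv), AcOH (1.5 equiv), THF, 0 °C
Reagents that add atoms: none
Why: Fluoride cleaves the aryl silyl ether, which is activated by the ortho acyl group. Acetic acid buffers the medium so that neither phenoxide nor fluoride opens the aryl ester, and O5 is still benzylated, so the lactone cannot migrate.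

Step 12
Reactants: 29 (4S)-5-(benzyloxy)-4-[4-(benzyloxy)phenyl]-7-hydroxy-8-(3-phenylpropanoyl)-3,4-dihydro-2H-chromen-2-one
Product: 30 (4S)-5,7-dihydroxy-4-(4-hydroxyphenyl)-8-(3-phenylpropanoyl)-3,4-dihydro-2H-chromen-2-one
Conditions: H2 (1 atm), Pd/C (10 wt %), EtOAc, rt
Reagents that add atoms: none
Why: Hydrogenolysis of both benzyl aryl ethers under neutral conditions; the chelated, electron-rich aryl ketone and the lactone are not reduced. The neutral, alcohol-free medium leaves no path for lactone migration to the freed O5 or for loss of configuration at C4.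

## Compound list

1 | 4-(benzyloxy)benzaldehyde | O=Cc1ccc(OCc2ccccc2)cc1 | starting material
2 | ethyl acetoacetate (ethyl 3-oxobutanoate) | CCOC(=O)CC(C)=O | starting material
3 | diethyl 2,4-diacetyl-3-[4-(benzyloxy)phenyl]pentanedioate (mixture of stereoisomers) | CCOC(=O)C(C(C)=O)C(c1ccc(OCc2ccccc2)cc1)C(C(C)=O)C(=O)OCC | intermediate (not isolated)
4 | 3-[4-(benzyloxy)phenyl]pentanedioic acid | OC(=O)CC(CC(=O)O)c1ccc(OCc2ccccc2)cc1 | intermediate
5 | 4-[4-(benzyloxy)phenyl]oxane-2,6-dione | O=C1CC(CC(=O)O1)c1ccc(OCc2ccccc2)cc1 | intermediate
6 | (3S)-3-[4-(benzyloxy)phenyl]-5-methoxy-5-oxopentanoic acid | COC(=O)C[C@@H](c1ccc(OCc2ccccc2)cc1)CC(=O)O | intermediate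
7 | benzyl alcohol | OCc1ccccc1 | starting material
8 | trichloroethylene | ClC=C(Cl)Cl | starting material
9 | dichloroacetylene | ClC#CCl | intermediate (not isolated)
10 | {[(E)-1,2-dichloroethenyl]oxy}methylbenzene | Cl/C=C(/Cl)OCc1ccccc1 | intermediate
11 | [(chloroethynyl)oxy]methylbenzene | ClC#COCc1ccccc1 | intermediate (not isolated)
12 | lithium (benzyloxy)ethynide | [Li]C#COCc1ccccc1 | intermediate (not isolated)
13 | (ethynyloxy)methylbenzene (benzyl ethynyl ether) | C#COCc1ccccc1 | intermediate
14 | methyl (3R)-3-[4-(benzyloxy)phenyl]-5-chloro-5-oxopentanoate | COC(=O)C[C@@H](c1ccc(OCc2ccccc2)cc1)CC(=O)Cl | intermediate (not isolated)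
15 | methyl (3R)-3-[4-(benzyloxy)phenyl]-5-oxopent-4-enoate (aldoketene) | COC(=O)C[C@@H](c1ccc(OCc2ccccc2)cc1)C=C=O | intermediate (not isolated)
16 | methyl (3R)-3-[4-(benzyloxy)phenyl]-3-[2-(benzyloxy)-4-oxocyclobut-2-en-1-yl]propanoate (both epimers at the ring carbon) | COC(=O)C[C@@H](c1ccc(OCc2ccccc2)cc1)C1C(=O)C=C1OCc1ccccc1 | intermediate
17 | ethyl 2-oxo-4-phenylbutanoate | CCOC(=O)C(=O)CCc1ccccc1 | starting material
18 | ethyl 2-(2-phenylethyl)-1,3-dioxolane-2-carboxylate | CCOC(=O)C1(CCc2ccccc2)OCCO1 | intermediate
19 | lithium 2,2-dibromo-1-[2-(2-phenylethyl)-1,3-dioxolan-2-yl]ethen-1-olate | [Li+].[O-]C(=C(Br)Br)C1(CCc2ccccc2)OCCO1 | intermediate (not isolated)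
20 | lithium 2-[2-(2-phenylethyl)-1,3-dioxolan-2-yl]ethyn-1-olate | [Li+].[O-]C#CC1(CCc2ccccc2)OCCO1 | intermediate (not isolated)
21 | triisopropyl({[2-(2-phenylethyl)-1,3-dioxolan-2-yl]ethynyl}oxy)silane | CC(C)[Si](C(C)C)(C(C)C)OC#CC1(CCc2ccccc2)OCCO1 | intermediate
22 | methyl (3R,4Z)-5-(benzyloxy)-3-[4-(benzyloxy)phenyl]-7-oxohepta-4,6-dienoate (side chain trans to the ketene carbon) | COC(=O)C[C@@H](c1ccc(OCc2ccccc2)cc1)/C=C(\OCc1ccccc1)C=C=O | intermediate (not isolated)
23 | methyl (3R,4Z)-5-(benzyloxy)-3-[4-(benzyloxy)phenyl]-5-{4-oxo-3-[2-(2-phenylethyl)-1,3-dioxolan-2-yl]-2-[(triisopropylsilyl)oxy]cyclobut-2-en-1-yl}pent-4-enoate (either configuration at the ring carbon) | COC(=O)C[C@@H](c1ccc(OCc2ccccc2)cc1)/C=C(\OCc1ccccc1)C1C(=O)C(C2(CCc3ccccc3)OCCO2)=C1O[Si](C(C)C)(C(C)C)C(C)C | intermediate (not isolated)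
24 | methyl (3R,4Z,6E)-5-(benzyloxy)-3-[4-(benzyloxy)phenyl]-9-oxo-8-[2-(2-phenylethyl)-1,3-dioxolan-2-yl]-7-[(triisopropylsilyl)oxy]nona-4,6,8-trienoate | COC(=O)C[C@@H](c1ccc(OCc2ccccc2)cc1)/C=C(\OCc1ccccc1)/C=C(/O[Si](C(C)C)(C(C)C)C(C)C)C(=C=O)C1(CCc2ccccc2)OCCO1 | intermediate (not isolated)
25 | methyl (3R)-3-[4-(benzyloxy)phenyl]-3-{2-(benzyloxy)-6-oxo-5-[2-(2-phenylethyl)-1,3-dioxolan-2-yl]-4-[(triisopropylsilyl)oxy]cyclohexa-2,4-dien-1-yl}propanoate (either configuration at the ring carbon) | COC(=O)C[C@@H](c1ccc(OCc2ccccc2)cc1)C1C(=O)C(C2(CCc3ccccc3)OCCO2)=C(O[Si](C(C)C)(C(C)C)C(C)C)C=C1OCc1ccccc1 | intermediate (not isolated)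
26 | methyl (3S)-3-[4-(benzyloxy)phenyl]-3-{6-(benzyloxy)-2-hydroxy-3-[2-(2-phenylethyl)-1,3-dioxolan-2-yl]-4-[(triisopropylsilyl)oxy]phenyl}propanoate | COC(=O)C[C@@H](c1ccc(OCc2ccccc2)cc1)c1c(OCc2ccccc2)cc(O[Si](C(C)C)(C(C)C)C(C)C)c(C2(CCc3ccccc3)OCCO2)c1O | intermediate
27 | methyl (3S)-3-[4-(benzyloxy)phenyl]-3-{6-(benzyloxy)-2-hydroxy-3-(3-phenylpropanoyl)-4-[(triisopropylsilyl)oxy]phenyl}propanoate | COC(=O)C[C@@H](c1ccc(OCc2ccccc2)cc1)c1c(OCc2ccccc2)cc(O[Si](C(C)C)(C(C)C)C(C)C)c(C(=O)CCc2ccccc2)c1O | intermediate (not isolated)
28 | (4S)-5-(benzyloxy)-4-[4-(benzyloxy)phenyl]-8-(3-phenylpropanoyl)-7-[(triisopropylsilyl)oxy]-3,4-dihydro-2H-chromen-2-one | O=C1C[C@@H](c2ccc(OCc3ccccc3)cc2)c2c(OCc3ccccc3)cc(O[Si](C(C)C)(C(C)C)C(C)C)c(C(=O)CCc3ccccc3)c2O1 | intermediate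
29 | (4S)-5-(benzyloxy)-4-[4-(benzyloxy)phenyl]-7-hydroxy-8-(3-phenylpropanoyl)-3,4-dihydro-2H-chromen-2-one | O=C1C[C@@H](c2ccc(OCc3ccccc3)cc2)c2c(OCc3ccccc3)cc(O)c(C(=O)CCc3ccccc3)c2O1 | intermediate
30 | (4S)-5,7-dihydroxy-4-(4-hydroxyphenyl)-8-(3-phenylpropanoyl)-3,4-dihydro-2H-chromen-2-one | O=C1C[C@@H](c2ccc(O)cc2)c2c(O)cc(O)c(C(=O)CCc3ccccc3)c2O1 | target

## Step count and least certain steps

Total: 12 steps. Longest linear sequence: 8 steps (steps 1, 2, 3, 6, 9, 10, 11, 12, from 1 to 30); steps 4–5 and 7–8 are side branches.

Step 9 (key step). The most likely failure is a slow [2+2] cycloaddition: the alkoxy group makes the vinylketene less electrophilic, and the reacting alkyne carbon is shielded by a quaternary ketal carbon and deactivated by its two oxygens, so ketene self-condensation or thermal loss of the ketal may win.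
Fallback (sets out from 16, comes back at 27): the ketone is carried as a flat 1,1-disubstituted alkene that is neither bulky nor electron-withdrawing.
- Commercial 2-methylbut-1-en-3-yne is dimetalated (n-BuLi, KOt-Bu, THF, −78 °C) and alkylated at the allylic carbon with benzyl bromide to give (3-methylidenepent-4-yn-1-yl)benzene F1.
- F1 is deprotonated (n-BuLi), the acetylide is oxidised on carbon with LiOOt-Bu (from t-BuOOH and LiN(SiMe3)2) and silylated on oxygen with i-Pr3SiOSO2CF3 in the same flask, giving triisopropyl[(3-methylidene-5-phenylpent-1-yn-1-yl)oxy]silane F2.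
- Heating F2 with 16 under the conditions of step 9 should give methyl (3S)-3-[4-(benzyloxy)phenyl]-3-{6-(benzyloxy)-2-hydroxy-3-(4-phenylbut-1-en-2-yl)-4-[(triisopropylsilyl)oxy]phenyl}propanoate F3.
- Lemieux–Johnson cleavage (OsO4 cat., NaIO4, 2,6-lutidine, dioxane/H2O) turns the alkene into the ketone 27, which is lactonised as in the second half of step 10.

Step 6. Dimerisation of the aldoketene and thermal loss of the fragile ynol ether 13 may outrun the cycloaddition, and slow exchange of the ester and acid chloride termini would erode enantiopurity.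
Fallback (sets out from 6, comes back at 30): the benzyl ynol ether is replaced by commercial, storable ethoxyacetylene, which can be used in large excess, and a Lewis-acid deprotection is accepted at the end.
- 6 is converted as in step 6 but with ethoxyacetylene to methyl (3R)-3-[4-(benzyloxy)phenyl]-3-(2-ethoxy-4-oxocyclobut-2-en-1-yl)propanoate F4.
- F4 and 21 under the conditions of step 9 should give methyl (3S)-3-[4-(benzyloxy)phenyl]-3-{6-ethoxy-2-hydroxy-3-[2-(2-phenylethyl)-1,3-dioxolan-2-yl]-4-[(triisopropylsilyl)oxy]phenyl}propanoate F5.
- The conditions of step 10 give (4S)-4-[4-(benzyloxy)phenyl]-5-ethoxy-8-(3-phenylpropanoyl)-7-[(triisopropylsilyl)oxy]-3,4-dihydro-2H-chromen-2-one F6.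
- The conditions of step 11 give (4S)-4-[4-(benzyloxy)phenyl]-5-ethoxy-7-hydroxy-8-(3-phenylpropanoyl)-3,4-dihydro-2H-chromen-2-one F7.
- BBr3 (excess), CH2Cl2, −78 → 0 °C cleaves the ethyl and benzyl ethers to give 30. This is less safe than hydrogenolysis for the lactone position and for C4, and is kept as a reserve for that reason.

Step 8. The 1,2-shift of a tertiary carbon bearing two oxygens in the carbenoid may fail, with fragmentation or protonation taking over.
Fallback (sets out from 18, comes back at 21): the alkyne is built first and oxidised afterwards.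
- i-Bu2AlH (toluene, −78 °C) reduces 18 to 2-(2-phenylethyl)-1,3-dioxolane-2-carbaldehyde F8.
- The Ohira–Bestmann reagent (K2CO3, MeOH) gives 2-ethynyl-2-(2-phenylethyl)-1,3-dioxolane F9.
- Deprotonation (n-BuLi), oxidation of the acetylide with LiOOt-Bu and O-silylation with i-Pr3SiCl give 21.

Step 3. Discrimination between the two enantiotopic carbonyl groups may be incomplete for the bulky para-benzyloxy substrate, or uncatalysed methanolysis may dilute the selectivity.
Fallback (sets out from 5, comes back at 6): resolution with recycling in place of enantiotopic-group selection.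
- 5 is opened in warm MeOH to the racemic 3-[4-(benzyloxy)phenyl]-5-methoxy-5-oxopentanoic acid F10.
- F10 is crystallised with 1-phenylethylamine as 1-phenylethan-1-aminium (3S)-3-[4-(benzyloxy)phenyl]-5-methoxy-5-oxopentanoate F11; whichever amine enantiomer gives the less soluble salt with the S acid is used.
- Acidification of F11 liberates 6; the mother liquor is saponified back to 4 and returned to step 2.

## Further compounds

F1 | step 9 | (3-methylidenepent-4-yn-1-yl)benzene | C#CC(=C)CCc1ccccc1
F2 | step 9 | triisopropyl[(3-methylidene-5-phenylpent-1-yn-1-yl)oxy]silane | CC(C)[Si](OC#CC(=C)CCc1ccccc1)(C(C)C)C(C)C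
F3 | step 9 | methyl (3S)-3-[4-(benzyloxy)phenyl]-3-{6-(benzyloxy)-2-hydroxy-3-(4-phenylbut-1-en-2-yl)-4-[(triisopropylsilyl)oxy]phenyl}propanoate | COC(=O)C[C@@H](c1ccc(OCc2ccccc2)cc1)c1c(OCc2ccccc2)cc(O[Si](C(C)C)(C(C)C)C(C)C)c(C(=C)CCc2ccccc2)c1O
F4 | step 6 | methyl (3R)-3-[4-(benzyloxy)phenyl]-3-(2-ethoxy-4-oxocyclobut-2-en-1-yl)propanoate | COC(=O)C[C@@H](c1ccc(OCc2ccccc2)cc1)C1C(=O)C=C1OCC
F5 | step 6 | methyl (3S)-3-[4-(benzyloxy)phenyl]-3-{6-ethoxy-2-hydroxy-3-[2-(2-phenylethyl)-1,3-dioxolan-2-yl]-4-[(triisopropylsilyl)oxy]phenyl}propanoate | COC(=O)C[C@@H](c1ccc(OCc2ccccc2)cc1)c1c(OCC)cc(O[Si](C(C)C)(C(C)C)C(C)C)c(C2(CCc3ccccc3)OCCO2)c1O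
F6 | step 6 | (4S)-4-[4-(benzyloxy)phenyl]-5-ethoxy-8-(3-phenylpropanoyl)-7-[(triisopropylsilyl)oxy]-3,4-dihydro-2H-chromen-2-one | O=C1C[C@@H](c2ccc(OCc3ccccc3)cc2)c2c(OCC)cc(O[Si](C(C)C)(C(C)C)C(C)C)c(C(=O)CCc3ccccc3)c2O1
F7 | step 6 | (4S)-4-[4-(benzyloxy)phenyl]-5-ethoxy-7-hydroxy-8-(3-phenylpropanoyl)-3,4-dihydro-2H-chromen-2-one | O=C1C[C@@H](c2ccc(OCc3ccccc3)cc2)c2c(OCC)cc(O)c(C(=O)CCc3ccccc3)c2O1
F8 | step 8 | 2-(2-phenylethyl)-1,3-dioxolane-2-carbaldehyde | O=CC1(CCc2ccccc2)OCCO1
F9 | step 8 | 2-ethynyl-2-(2-phenylethyl)-1,3-dioxolane | C#CC1(CCc2ccccc2)OCCO1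
F10 | step 3 | racemic 3-[4-(benzyloxy)phenyl]-5-methoxy-5-oxopentanoic acid | COC(=O)CC(CC(=O)O)c1ccc(OCc2ccccc2)cc1
F11 | step 3 | 1-phenylethan-1-aminium (3S)-3-[4-(benzyloxy)phenyl]-5-methoxy-5-oxopentanoate (hand of the amine not drawn) | CC([NH3+])c1ccccc1.COC(=O)C[C@@H](c1ccc(OCc2ccccc2)cc1)CC(=O)[O-]
A1 | alternative 1 | 1-{4,6-bis(benzyloxy)-3-[4-(benzyloxy)phenyl]-1-benzofuran-7-yl}-3-phenylpropan-1-one | O=C(CCc1ccccc1)c1c(OCc2ccccc2)cc(OCc2ccccc2)c2c(-c3ccc(OCc4ccccc4)cc3)coc12
A2 | alternative 1 | 5,7-bis(benzyloxy)-4-[4-(benzyloxy)phenyl]-3-chloro-8-(3-phenylpropanoyl)chromenylium chloride | Clc1c[o+]c2c(C(=O)CCc3ccccc3)c(OCc3ccccc3)cc(OCc3ccccc3)c2c1-c1ccc(OCc2ccccc2)cc1.[Cl-]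
A3 | alternative 2 | (3S)-4,6-bis(benzyloxy)-3-[4-(benzyloxy)phenyl]-2,3-dihydro-1H-inden-1-one | O=C1C[C@@H](c2ccc(OCc3ccccc3)cc2)c2c(OCc3ccccc3)cc(OCc3ccccc3)cc21
A4 | alternative 2 | (4S)-5,7-bis(benzyloxy)-4-[4-(benzyloxy)phenyl]-3,4-dihydro-2H-chromen-2-one | O=C1C[C@@H](c2ccc(OCc3ccccc3)cc2)c2c(OCc3ccccc3)cc(OCc3ccccc3)cc2O1
A5 | alternative 3 | methyl (3S)-3-[4-(benzyloxy)phenyl]-3-[4-(benzyloxy)-2-oxo-6-(2-oxo-4-phenylbutyl)-2H-pyran-3-yl]propanoate | COC(=O)C[C@@H](c1ccc(OCc2ccccc2)cc1)c1c(OCc2ccccc2)cc(CC(=O)CCc2ccccc2)oc1=O
A6 | alternative 3 | (4S)-5-(benzyloxy)-4-[4-(benzyloxy)phenyl]-7-hydroxy-8-(3-phenylpropanoyl)-3,4-dihydro-2H-chromen-2-one | O=C1C[C@@H](c2ccc(OCc3ccccc3)cc2)c2c(OCc3ccccc3)cc(O)c(C(=O)CCc3ccccc3)c2O1
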